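Rings A, C and B denote the 4'-hydroxyflavanone, rings D, F and E with double-primed locants the 4'-methoxyflavanone. The route rests on opening ring F across C2''–C3'' and C4''–C4a'', which leaves a p-methoxybenzyl ether on the ring D oxygen O1'' and a ketene unit. In the key step DDQ oxidises this ether to an O-aryl oxocarbenium ion paired with a chiral anion; ethoxyacetylene adds through its terminal carbon and ring D closes ring F at C4a'', its only free position ortho to O1''. The precursor, a benzyl-protected 3-aryl flavanone, comes from asymmetric conjugate arylation of a chromone and an ortho-selective sulfonium [2,3] shift.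

Key step: step 7

Remark: compounds 1, 4, 8, 13 and 15 are taken as commercially available.
Remark: for the chiral catalysts of steps 2 and 7 the antipode that leads to the stated configuration is assigned in a preliminary screen; both antipodes are accessible.

Step 1
Reactants: 1 1-[2,4-bis(benzyloxy)-6-hydroxyphenyl]ethanone
Product: 3 5,7-bis(benzyloxy)-4H-chromen-4-one, via enaminone 2 (not isolated)
Conditions: DMF-DMA (2 equiv), toluene, 95 °C; then conc. HCl, CH2Cl2, 40 °C
Reagents that add atoms: N,N-dimethylformamide dimethyl acetal, COC(OC)N(C)C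
Why: Enaminone formation at the acetyl methyl group followed by acid-promoted addition of the phenol and loss of dimethylamine is the standard chromone synthesis from 2'-hydroxyacetophenones; no stereocentre is formed.

Step 2
Reactants: 3 5,7-bis(benzyloxy)-4H-chromen-4-one; 4 [4-(benzyloxy)phenyl]boronic acid
Product: 5 (2R)-5,7-bis(benzyloxy)-2-[4-(benzyloxy)phenyl]chroman-4-one
Conditions: [Rh(OH)(cod)]2 (3 mol%), MeO-F12-BIPHEP (7 mol%), toluene/H2O, 40 °C
Reagents that add atoms: none
Why: Hayashi–Miyaura-type rhodium-catalysed asymmetric 1,4-addition of an arylboronic acid to a chromone, in which the chiral diphosphine selects the face of C2 to which the aryl–rhodium species adds and so sets C2 (R).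

Step 3
Reactants: 5 (2R)-5,7-bis(benzyloxy)-2-[4-(benzyloxy)phenyl]chroman-4-one
Product: 7 (2S,3S)-5,7-bis(benzyloxy)-2-[4-(benzyloxy)phenyl]-3-(methylsulfanyl)chroman-4-one, via silyl enol ether 6 (not isolated)
Conditions: TMSOTf, Et3N, CH2Cl2, 0 °C; then DMTSF, −40 °C to 0 °C
Reagents that add atoms: dimethyl(methylthio)sulfonium tetrafluoroborate (DMTSF), C[S+](C)SC.F[B-](F)(F)F
Why: Soft enolisation gives the silyl enol ether without a free enolate that could open ring C, and electrophilic sulfenylation of the enol ether then places SMe at C3 anti to the C2 aryl group; C2 is untouched (its descriptor becomes S only because sulfur raises the rank of C3) and the C3 configuration is of no consequence.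

Step 4
Reactants: 7 (2S,3S)-5,7-bis(benzyloxy)-2-[4-(benzyloxy)phenyl]-3-(methylsulfanyl)chroman-4-one; 8 3,5-bis(benzyloxy)phenol
Product: 11 (2S,3R)-5,7-bis(benzyloxy)-2-[4-(benzyloxy)phenyl]-3-[2,4-bis(benzyloxy)-6-hydroxyphenyl]-3-(methylsulfanyl)chroman-4-one, via chlorosulfonium salt 9 (not isolated), via aryloxysulfonium salt 10 (not isolated)
Conditions: NCS (1.0 equiv), CH2Cl2, −78 °C; then 8, −78 °C; then Et3N, −78 °C to 0 °C
Reagents that add atoms: none
Why: Gassman ortho-alkylation of a phenol: S-chlorination, exchange of chloride for the phenoxy group and deprotonation at C3 give a ketone-stabilised ylide that undergoes a [2,3]-sigmatropic shift onto an ortho carbon of 8 (both are equivalent) and rearomatises, so ring D is bonded to C3 directly beside the free hydroxyl group that later becomes O1''; ring D should enter anti to the C2 aryl group, but this centre is reset in step 5.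

Step 5
Reactants: 11 (2S,3R)-5,7-bis(benzyloxy)-2-[4-(benzyloxy)phenyl]-3-[2,4-bis(benzyloxy)-6-hydroxyphenyl]-3-(methylsulfanyl)chroman-4-one
Product: 12 (2R,3S)-5,7-bis(benzyloxy)-2-[4-(benzyloxy)phenyl]-3-[2,4-bis(benzyloxy)-6-hydroxyphenyl]chroman-4-one
Conditions: Zn dust, AcOH, THF, 25 °C
Reagents that add atoms: none
Why: Reductive cleavage of a C–S bond alpha to a ketone (desulfurisation of an α-thio ketone); protonation of the enol under the acidic conditions should give the thermodynamically favoured 2,3-trans isomer with both aryl groups equatorial, which sets C3 (S) relative to C2 (R).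

Step 6
Reactants: 12 (2R,3S)-5,7-bis(benzyloxy)-2-[4-(benzyloxy)phenyl]-3-[2,4-bis(benzyloxy)-6-hydroxyphenyl]chroman-4-one; 13 4-methoxybenzyl alcohol
Product: 14 (2R,3S)-5,7-bis(benzyloxy)-2-[4-(benzyloxy)phenyl]-3-{2,4-bis(benzyloxy)-6-[(4-methoxybenzyl)oxy]phenyl}chroman-4-one
Conditions: PPh3, DIAD, THF, 0 °C to 25 °C
Reagents that add atoms: none
Why: Mitsunobu etherification of the ring D phenol under neutral conditions, which avoids base-induced opening of ring C; no stereocentre is touched.

Step 7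
Reactants: 14 (2R,3S)-5,7-bis(benzyloxy)-2-[4-(benzyloxy)phenyl]-3-{2,4-bis(benzyloxy)-6-[(4-methoxybenzyl)oxy]phenyl}chroman-4-one; 15 ethoxyacetylene
Product: 18 (2R,3S)-5,7-bis(benzyloxy)-2-[4-(benzyloxy)phenyl]-3-[(2S)-5,7-bis(benzyloxy)-2-(4-methoxyphenyl)-4-oxochroman-8-yl]chroman-4-one, via oxocarbenium ion pair 16 (not isolated), via 4-ethoxy-2H-chromene 17 (not isolated)
Conditions: DDQ (1.1 equiv), 4 Å molecular sieves, CH2Cl2, 0 °C; then chiral imidodiphosphorimidate Brønsted acid (IDPi type, 10 mol%), 15 (3 equiv, slow addition), −78 °C; then 1 M HCl, THF/H2O, 0 °C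
Reagents that add atoms: water, O
Why: Proposed new method: DDQ removes a hydride from the p-methoxybenzyl CH2 of 14 to give the O-aryl oxocarbenium ion 16 (cation across O1''–C2''), the chiral acid exchanges the DDQH anion for its own confined anion, the terminal carbon of ethoxyacetylene attacks C2'' (bond C2''–C3''), the resulting ketene-oxonium carbon C4'' is captured by ring D at C4a'' (bond C4''–C4a''), loss of the ring proton returns the acid, and aqueous HCl hydrolyses enol ether 17 to the ketone. The closest known reaction types are the oxa-Povarov reaction (Lewis-acid [4+2] annulation of O-aryl oxocarbenium ions with alkenes), DDQ-mediated oxocarbenium formation from p-methoxybenzyl ethers with capture by π-nucleophiles, and Friedel–Crafts capture of ketene-iminium ions; their combination with an ynol ether under a chiral counteranion has not been shown. Ring F closes in the second bond-forming event as a six-membered cation–arene (Friedel–Crafts) cyclisation, so the whole is a stepwise polar [4+2] annulation with inverse electron demand. The only new stereocentre, C2'', is set when the alkyne adds to one face of the planar oxocarbenium ion, which is governed by the chiral anion (catalyst control; the remote centres C2 and C3 are not relied upon), and because the two C2'' epimers are diastereomers the minor one should be removable by chromatography. The step needs hydride abstraction at the p-methoxybenzyl CH2 only (it is the sole primary p-alkoxybenzylic ether, whereas C2–H of ring C is tertiary and deactivated by the C4 carbonyl and plain benzyl ethers are inert to DDQ in the cold), attack through the terminal alkyne carbon (the ethoxy group stabilises the cation at C4''), and closure at C4a'' (the only free position ortho to O1'', since C8'' carries ring C).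

Step 8
Reactants: 18 (2R,3S)-5,7-bis(benzyloxy)-2-[4-(benzyloxy)phenyl]-3-[(2S)-5,7-bis(benzyloxy)-2-(4-methoxyphenyl)-4-oxochroman-8-yl]chroman-4-one
Product: 19 (2R,3S)-5,7-dihydroxy-2-(4-hydroxyphenyl)-3-[(2S)-5,7-dihydroxy-2-(4-methoxyphenyl)-4-oxochroman-8-yl]chroman-4-one
Conditions: H2 (1 atm), Pd/C, EtOAc/MeOH, 25 °C
Reagents that add atoms: none
Why: Hydrogenolysis of the five benzyl ethers under neutral conditions, which should leave the aryl methyl ether, both ketones and the three stereocentres untouched.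

Compound list
1 | 1-[2,4-bis(benzyloxy)-6-hydroxyphenyl]ethanone | CC(=O)c1c(O)cc(OCc2ccccc2)cc1OCc1ccccc1 | starting material
2 | (E)-1-[2,4-bis(benzyloxy)-6-hydroxyphenyl]-3-(dimethylamino)prop-2-en-1-one | CN(C)/C=C/C(=O)c1c(O)cc(OCc2ccccc2)cc1OCc1ccccc1 | intermediate (not isolated)
3 | 5,7-bis(benzyloxy)-4H-chromen-4-one | O=c1ccoc2cc(OCc3ccccc3)cc(OCc3ccccc3)c12 | intermediate
4 | [4-(benzyloxy)phenyl]boronic acid | OB(O)c1ccc(OCc2ccccc2)cc1 | starting material
5 | (2R)-5,7-bis(benzyloxy)-2-[4-(benzyloxy)phenyl]chroman-4-one | O=C1C[C@H](c2ccc(OCc3ccccc3)cc2)Oc2cc(OCc3ccccc3)cc(OCc3ccccc3)c21 | intermediate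
6 | (2R)-5,7-bis(benzyloxy)-2-[4-(benzyloxy)phenyl]-4-(trimethylsilyloxy)-2H-chromene | C[Si](C)(C)OC1=C[C@H](c2ccc(OCc3ccccc3)cc2)Oc2cc(OCc3ccccc3)cc(OCc3ccccc3)c21 | intermediate (not isolated)
7 | (2S,3S)-5,7-bis(benzyloxy)-2-[4-(benzyloxy)phenyl]-3-(methylsulfanyl)chroman-4-one (2,3-trans; same spatial arrangement at C2 as in 5) | CS[C@@H]1C(=O)c2c(OCc3ccccc3)cc(OCc3ccccc3)cc2O[C@H]1c1ccc(OCc2ccccc2)cc1 | intermediate
8 | 3,5-bis(benzyloxy)phenol | Oc1cc(OCc2ccccc2)cc(OCc2ccccc2)c1 | starting material
9 | S-chloro sulfonium succinimidate of 7 (carbon centres as in 7, sulfur centre undefined) | C[S+](Cl)[C@@H]1C(=O)c2c(OCc3ccccc3)cc(OCc3ccccc3)cc2O[C@H]1c1ccc(OCc2ccccc2)cc1.O=C1CCC(=O)[N-]1 | intermediate (not isolated)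
10 | S-[3,5-bis(benzyloxy)phenoxy] sulfonium chloride of 7 (carbon centres as in 7, sulfur centre undefined) | C[S+](Oc1cc(OCc2ccccc2)cc(OCc2ccccc2)c1)[C@@H]1C(=O)c2c(OCc3ccccc3)cc(OCc3ccccc3)cc2O[C@H]1c1ccc(OCc2ccccc2)cc1.[Cl-] | intermediate (not isolated)
11 | (2S,3R)-5,7-bis(benzyloxy)-2-[4-(benzyloxy)phenyl]-3-[2,4-bis(benzyloxy)-6-hydroxyphenyl]-3-(methylsulfanyl)chroman-4-one (ring D trans to the C2 aryl group) | Oc1cc(OCc2ccccc2)cc(OCc2ccccc2)c1[C@]1(SC)C(=O)c2c(OCc3ccccc3)cc(OCc3ccccc3)cc2O[C@H]1c1ccc(OCc2ccccc2)cc1 | intermediate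
12 | (2R,3S)-5,7-bis(benzyloxy)-2-[4-(benzyloxy)phenyl]-3-[2,4-bis(benzyloxy)-6-hydroxyphenyl]chroman-4-one | Oc1cc(OCc2ccccc2)cc(OCc2ccccc2)c1[C@@H]1C(=O)c2c(OCc3ccccc3)cc(OCc3ccccc3)cc2O[C@H]1c1ccc(OCc2ccccc2)cc1 | intermediate
13 | 4-methoxybenzyl alcohol | COc1ccc(CO)cc1 | starting material
14 | (2R,3S)-5,7-bis(benzyloxy)-2-[4-(benzyloxy)phenyl]-3-{2,4-bis(benzyloxy)-6-[(4-methoxybenzyl)oxy]phenyl}chroman-4-one | COc1ccc(COc2cc(OCc3ccccc3)cc(OCc3ccccc3)c2[C@@H]2C(=O)c3c(OCc4ccccc4)cc(OCc4ccccc4)cc3O[C@H]2c2ccc(OCc3ccccc3)cc2)cc1 | intermediate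
15 | ethoxyacetylene (ethoxyethyne) | CCOC#C | starting material
16 | O-aryl oxocarbenium ion from 14, as its ion pair with the DDQH anion | COc1ccc(C=[O+]c2cc(OCc3ccccc3)cc(OCc3ccccc3)c2[C@@H]2C(=O)c3c(OCc4ccccc4)cc(OCc4ccccc4)cc3O[C@H]2c2ccc(OCc3ccccc3)cc2)cc1.[O-]c1c(Cl)c(Cl)c(O)c(C#N)c1C#N | intermediate (not isolated)
17 | (2R,3S)-5,7-bis(benzyloxy)-2-[4-(benzyloxy)phenyl]-3-[(2S)-5,7-bis(benzyloxy)-4-ethoxy-2-(4-methoxyphenyl)-2H-chromen-8-yl]chroman-4-one | COc1ccc([C@@H]2C=C(OCC)c3c(OCc6ccccc6)cc(OCc6ccccc6)c([C@@H]4C(=O)c5c(OCc6ccccc6)cc(OCc6ccccc6)cc5O[C@H]4c4ccc(OCc6ccccc6)cc4)c3O2)cc1 | intermediate (not isolated)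
18 | (2R,3S)-5,7-bis(benzyloxy)-2-[4-(benzyloxy)phenyl]-3-[(2S)-5,7-bis(benzyloxy)-2-(4-methoxyphenyl)-4-oxochroman-8-yl]chroman-4-one | COc1ccc([C@@H]2CC(=O)c3c(OCc6ccccc6)cc(OCc6ccccc6)c([C@@H]4C(=O)c5c(OCc6ccccc6)cc(OCc6ccccc6)cc5O[C@H]4c4ccc(OCc6ccccc6)cc4)c3O2)cc1 | intermediate
19 | (2R,3S)-5,7-dihydroxy-2-(4-hydroxyphenyl)-3-[(2S)-5,7-dihydroxy-2-(4-methoxyphenyl)-4-oxochroman-8-yl]chroman-4-one | COc1ccc([C@@H]2CC(=O)c3c(O)cc(O)c([C@@H]4C(=O)c5c(O)cc(O)cc5O[C@H]4c4ccc(O)cc4)c3O2)cc1 | target

Total step count: 8. Longest linear sequence: 8 steps (1 to 19).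

Steps most likely to fail

1. Step 7 (key step). The risks as processes are:
- hydride abstraction by DDQ at other activated C–H bonds (C2–H or C3–H of ring C, leading to dehydrogenation);
- consumption of the ynol ether by the acid or by residual DDQ before it meets the oxocarbenium ion;
- an unselective background reaction of the DDQH ion pair that erodes facial selectivity at C2''.

The fallback sets out from phenol 12 and comes back at 18, and uses classical flavanone chemistry. Phenol 12 is acylated with (E)-4-methoxycinnamoyl chloride (Et3N, DMAP, CH2Cl2) to give 2-[(2R,3S)-5,7-bis(benzyloxy)-2-[4-(benzyloxy)phenyl]-4-oxochroman-3-yl]-3,5-bis(benzyloxy)phenyl (E)-3-(4-methoxyphenyl)prop-2-enoate F1. A Fries rearrangement (BF3·OEt2 in 1,2-dichloroethane, or photochemically) moves the acyl group to C4a'', the only free ortho position, and gives the 2'-hydroxychalcone (2R,3S)-5,7-bis(benzyloxy)-2-[4-(benzyloxy)phenyl]-3-{4,6-bis(benzyloxy)-2-hydroxy-3-[(E)-3-(4-methoxyphenyl)prop-2-enoyl]phenyl}chroman-4-one F2. Acid-mediated oxa-Michael closure of ring F and chromatographic separation of the two C2'' diastereomers should then deliver 18.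

2. Step 4. The risks as processes are:
- Pummerer-type collapse of the S-activated sulfide before the phenol has bound to sulfur;
- elimination towards the flavone;
- ring chlorination of the electron-rich phenol by NCS.

The fallback sets out from 7 and comes back at 11. Sulfide 7 is treated with NCS alone (CCl4, 0 °C) so that the Pummerer product (2S)-5,7-bis(benzyloxy)-2-[4-(benzyloxy)phenyl]-3-chloro-3-(methylsulfanyl)chroman-4-one F3 is formed on purpose. F3 is then used in a SnCl4-promoted Friedel–Crafts alkylation of phenol 8 (CH2Cl2, −78 °C). The isomer attached ortho to the hydroxyl group is 11, which is separated from the para-attached regioisomer by chromatography.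

3. Step 8. The risks as processes are over-reduction (hydrogenolysis of the benzylic C2–O1 and C2''–O1'' bonds, reduction of the ketones) and incomplete removal of the five benzyl groups. The fallback sets out from 18 and gives 19 directly: Lewis-acid debenzylation with BCl3 and pentamethylbenzene as cation scavenger (CH2Cl2, −78 °C). The aryl methyl ether, which is not ortho to a carbonyl group, should survive. No new compound is made.

Further compounds
F1 | step 7 | 2-[(2R,3S)-5,7-bis(benzyloxy)-2-[4-(benzyloxy)phenyl]-4-oxochroman-3-yl]-3,5-bis(benzyloxy)phenyl (E)-3-(4-methoxyphenyl)prop-2-enoate | COc1ccc(/C=C/C(=O)Oc2cc(OCc3ccccc3)cc(OCc3ccccc3)c2[C@@H]2C(=O)c3c(OCc4ccccc4)cc(OCc4ccccc4)cc3O[C@H]2c2ccc(OCc3ccccc3)cc2)cc1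
F2 | step 7 | (2R,3S)-5,7-bis(benzyloxy)-2-[4-(benzyloxy)phenyl]-3-{4,6-bis(benzyloxy)-2-hydroxy-3-[(E)-3-(4-methoxyphenyl)prop-2-enoyl]phenyl}chroman-4-one | COc1ccc(/C=C/C(=O)c2c(O)c([C@@H]3C(=O)c4c(OCc5ccccc5)cc(OCc5ccccc5)cc4O[C@H]3c3ccc(OCc4ccccc4)cc3)c(OCc3ccccc3)cc2OCc2ccccc2)cc1
F3 | step 4 | (2S)-5,7-bis(benzyloxy)-2-[4-(benzyloxy)phenyl]-3-chloro-3-(methylsulfanyl)chroman-4-one | CSC1(Cl)C(=O)c2c(OCc3ccccc3)cc(OCc3ccccc3)cc2O[C@H]1c1ccc(OCc2ccccc2)cc1
F0 | step 8 | none | none
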